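**Strategy**

1. Retrosynthesis: the C3 carbinol is traced to its epimer (C3–O bond exchanged by SN2 through a chloroacetate). The oxirane C6–O bond and the C4=C5 alkene are traced to a peroxide bridging C1 and C4. The C1–O and C4–O bonds are then cut together (retro-[4+2], loss of O2) to a cyclohexa-1,3-diene. Last, the two benzoate O–acyl bonds and the C1–CH2 bond are cut back to the cis-dihydrodiol of bromobenzene.
2. Enabling feature (C1 = quaternary carbon with CH2OBz, C2 = CHOBz, C3 = CHOH, C4=C5 alkene, C6 = oxirane CH): a cis-fused C1–O–C6 oxirane allylic to C4=C5 is a cyclohexa-1,3-diene monoepoxide, which is what a C1/C4 endoperoxide gives on loss of one oxygen atom. The C1=C6–C5=C4 diene with oxygens at C2 and C3 is a benzene ring after cis-dihydroxylation.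
3. Forward order: the carbocycle is purchased as the dearomatized diene diol. The C1 carbon is attached by Stille coupling, both benzoates are installed, and singlet oxygen closes the peroxide bridge across C1/C4. Phosphine then contracts the bridge to the oxirane, which is the last ring to close.
4. Stereochemistry: C2 comes with the purchased diol. C1 and C6 follow from oxygen adding anti to the cis C2/C3 substituents. C3 is purchased with the opposite configuration and inverted at the end by a Mitsunobu reaction.

Key step: step 4

Assumption: the (1S,2S) cis-dihydrodiol of bromobenzene (fermentation product) and (tributylstannyl)methanol are taken as purchasable; the locants C1–C6 defined above are used for every intermediate.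

**Route**

Step 1
Reactants: 1 (1S,2S)-3-bromocyclohexa-3,5-diene-1,2-diol
Product: 2 (1S,6S)-2-bromo-6-[(tert-butyldimethylsilyl)oxy]cyclohexa-2,4-dien-1-ol (silyl ether on the hydroxyl remote from bromine)
Conditions: TBSCl (1.05 equiv), imidazole, DMF, −10 → 0 °C
Reagents that add atoms: tert-butyldimethylsilyl chloride, CC(C)(C)[Si](C)(C)Cl
Why: Kinetic mono-silylation of a cis-diol, in which the hydroxyl remote from bromine (the future C3–OH) is the less hindered one, so one equivalent of silyl chloride in the cold should stop at the distal ether without touching a stereocentre.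

Step 2
Reactants: 2 distal mono-TBS bromodiene; 3 (tributylstannyl)methanol
Product: 4 (1R,6S)-6-[(tert-butyldimethylsilyl)oxy]-2-(hydroxymethyl)cyclohexa-2,4-dien-1-ol
Conditions: Pd(PPh3)4 (cat.), CuI, CsF, DMF, 40 °C, degassed, dark
Reagents that add atoms: none
Why: Migita–Kosugi–Stille hydroxymethylation, in which zerovalent palladium inserts into the alkenyl C–Br bond and the α-oxygenated CH2OH group is transferred from tin (assisted by CuI and fluoride) in preference to butyl; the free C2 hydroxyl and the C3 silyl ether are poor leaving groups toward palladium, so the diene should survive the near-neutral, mild conditions.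

Step 3
Reactants: 4 hydroxymethyl diene; 5 benzoyl chloride (two equivalents enter the product)
Product: 6 (1R,6S)-2-[(benzoyloxy)methyl]-6-[(tert-butyldimethylsilyl)oxy]cyclohexa-2,4-dien-1-yl benzoate
Conditions: BzCl (2.5 equiv), pyridine, DMAP (cat.), CH2Cl2, 0 °C → rt
Reagents that add atoms: none
Why: DMAP-catalysed O-acylation of the primary allylic and the hindered secondary C2 hydroxyl with an acid chloride, under cold basic conditions that avoid acid-induced aromatization and silyl migration and leave both stereocentres untouched.

Step 4
Reactants: 6 dibenzoate diene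
Product: 7 [(1R,4R,7S,8R)-7-(benzoyloxy)-8-[(tert-butyldimethylsilyl)oxy]-2,3-dioxabicyclo[2.2.2]oct-5-en-1-yl]methyl benzoate (peroxide bridge across C1/C4 anti to the C2 benzoate and the C3 silyl ether)
Conditions: O2, 5,10,15,20-tetraphenylporphyrin (cat.), white LED, CH2Cl2, −30 °C
Reagents that add atoms: dioxygen (reacting as singlet oxygen), O=O
Why: Energy transfer from the excited porphyrin gives singlet oxygen, which adds to the ring-locked s-cis diene in a concerted suprafacial [4+2] cycloaddition, forming the C1–O and C4–O bonds in one event; the closest known reaction type is the sensitized photooxygenation of protected arene cis-dihydrodiols to bicyclic endoperoxides. The peroxide bridge, and with it both six-membered 1,2-dioxygenated rings of the 2,3-dioxabicyclo[2.2.2]octene, closes by cycloaddition across the diene termini C1 and C4. The two new stereocentres C1 and C4 are set together by the face of approach: the cis C2 benzoate and C3 silyl ether cover one face, so oxygen should enter anti to both, which relays the purchased C2 configuration to the quaternary C1. The step needs facial selectivity and [4+2] rather than ene reactivity; the first is secured by the cis-disposed C2/C3 substituents and the second by the cisoid cyclohexadiene geometry, while the low temperature keeps the diene from dimerizing or aromatizing and the peroxide from rearranging to a bis-epoxide.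

Step 5
Reactants: 7 C1/C4 endoperoxide
Product: 9 [(1S,2S,3S,6S)-2-(benzoyloxy)-3-[(tert-butyldimethylsilyl)oxy]-7-oxabicyclo[4.1.0]hept-4-en-1-yl]methyl benzoate, via oxyphosphonium alkoxide betaine 8 (not isolated)
Conditions: PPh3 (1.1 equiv), CH2Cl2, −30 °C → rt
Reagents that add atoms: none
Why: Deoxygenation of an unsaturated bicyclic endoperoxide by trivalent phosphorus, in which phosphorus attacks the less hindered peroxide oxygen (on secondary C4) and the freed tertiary C1 alkoxide of betaine 8 closes onto C6 in a syn SN2′ 3-exo displacement that expels Ph3P=O from C4, moves the alkene to C4=C5 and keeps the oxirane oxygen on the face the peroxide occupied, so C6 is set by C1.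

Step 6
Reactants: 9 vinyl oxirane C3 silyl ether
Product: 10 [(1S,2S,3S,6S)-2-(benzoyloxy)-3-hydroxy-7-oxabicyclo[4.1.0]hept-4-en-1-yl]methyl benzoate (3-epi-target with C3–OH cis to the C2 benzoate)
Conditions: Bu4NF/AcOH (equimolar), THF, 0 °C → rt
Reagents that add atoms: none
Why: Fluoride-induced Si–O cleavage, buffered with acetic acid so that the liberated C3 oxygen is protonated before the cis-vicinal benzoate can migrate, and mild enough for both esters and the vinyl oxirane; C3 keeps its configuration.

Step 7
Reactants: 10 3-epi alcohol
Product: 11 [(1S,2S,3R,6S)-2-(benzoyloxy)-3-(2-chloroacetoxy)-7-oxabicyclo[4.1.0]hept-4-en-1-yl]methyl benzoate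
Conditions: PPh3, diisopropyl azodicarboxylate (premixed), then ClCH2CO2H and 10, toluene, 0 °C → rt
Reagents that add atoms: chloroacetic acid, OC(=O)CCl
Why: Mitsunobu reaction, in which the oxyphosphonium of the secondary allylic C3 alcohol is displaced by chloroacetate in an SN2 step with inversion; the acidic pronucleophile favours substitution at a flanked carbinol, and the C2 benzoate, being cis to the leaving group, cannot participate and leaves the entering face open.

Step 8
Reactants: 11 C3-inverted chloroacetate
Product: 12 [(1S,2S,3R,6S)-2-(benzoyloxy)-3-hydroxy-7-oxabicyclo[4.1.0]hept-4-en-1-yl]methyl benzoate (CNP0285759.2)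
Conditions: H2NNHCS2− i-Pr2NEtH+ (made in the flask from N2H4·H2O, CS2 and i-Pr2NEt), 2,6-lutidine/AcOH, dioxane, 20 °C
Reagents that add atoms: none
Why: Chemoselective dechloroacetylation, in which the dithiocarbazate sulfur alkylates the α-chloro ester and the hydrazine nitrogen then lactamizes onto that ester carbonyl, releasing the C3 alcohol under near-neutral conditions that should leave the two benzoates and the vinyl oxirane intact and no stereocentre affected.

**Compound list**

1 | (1S,2S)-3-bromocyclohexa-3,5-diene-1,2-diol | BrC1=CC=C[C@H](O)[C@@H]1O | starting material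
2 | (1S,6S)-2-bromo-6-[(tert-butyldimethylsilyl)oxy]cyclohexa-2,4-dien-1-ol | BrC1=CC=C[C@H](O[Si](C)(C)C(C)(C)C)[C@@H]1O | intermediate
3 | (tributylstannyl)methanol | CCCC[Sn](CCCC)(CCCC)CO | starting material
4 | (1R,6S)-6-[(tert-butyldimethylsilyl)oxy]-2-(hydroxymethyl)cyclohexa-2,4-dien-1-ol | OCC1=CC=C[C@H](O[Si](C)(C)C(C)(C)C)[C@@H]1O | intermediate
5 | benzoyl chloride | O=C(Cl)c1ccccc1 | starting material
6 | (1R,6S)-2-[(benzoyloxy)methyl]-6-[(tert-butyldimethylsilyl)oxy]cyclohexa-2,4-dien-1-yl benzoate | O=C(OCC1=CC=C[C@H](O[Si](C)(C)C(C)(C)C)[C@@H]1OC(=O)c1ccccc1)c1ccccc1 | intermediate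
7 | [(1R,4R,7S,8R)-7-(benzoyloxy)-8-[(tert-butyldimethylsilyl)oxy]-2,3-dioxabicyclo[2.2.2]oct-5-en-1-yl]methyl benzoate (peroxide anti to both ring oxygens) | O=C(OC[C@]12OO[C@H](C=C1)[C@H](O[Si](C)(C)C(C)(C)C)[C@@H]2OC(=O)c1ccccc1)c1ccccc1 | intermediate
8 | betaine from 7 and PPh3: C1 alkoxide and C4 triphenylphosphoniooxy group on the same face, C5=C6 alkene, C2 benzoate and C3 silyl ether on the opposite face | O=C(OC[C@]1([O-])C=C[C@@H](O[P+](c2ccccc2)(c2ccccc2)c2ccccc2)[C@H](O[Si](C)(C)C(C)(C)C)[C@@H]1OC(=O)c1ccccc1)c1ccccc1 | intermediate (not isolated)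
9 | [(1S,2S,3S,6S)-2-(benzoyloxy)-3-[(tert-butyldimethylsilyl)oxy]-7-oxabicyclo[4.1.0]hept-4-en-1-yl]methyl benzoate | O=C(OC[C@]12O[C@H]1C=C[C@H](O[Si](C)(C)C(C)(C)C)[C@@H]2OC(=O)c1ccccc1)c1ccccc1 | intermediate
10 | [(1S,2S,3S,6S)-2-(benzoyloxy)-3-hydroxy-7-oxabicyclo[4.1.0]hept-4-en-1-yl]methyl benzoate | O=C(OC[C@]12O[C@H]1C=C[C@H](O)[C@@H]2OC(=O)c1ccccc1)c1ccccc1 | intermediate
11 | [(1S,2S,3R,6S)-2-(benzoyloxy)-3-(2-chloroacetoxy)-7-oxabicyclo[4.1.0]hept-4-en-1-yl]methyl benzoate | O=C(OC[C@]12O[C@H]1C=C[C@@H](OC(=O)CCl)[C@@H]2OC(=O)c1ccccc1)c1ccccc1 | intermediate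
12 | [(1S,2S,3R,6S)-2-(benzoyloxy)-3-hydroxy-7-oxabicyclo[4.1.0]hept-4-en-1-yl]methyl benzoate (CNP0285759.2) | O=C(OC[C@]12O[C@H]1C=C[C@@H](O)[C@@H]2OC(=O)c1ccccc1)c1ccccc1 | target

**Count and risks**

Total step count: 8. Longest linear sequence: 8 steps (1 → 12).

Step 2. What may go wrong: transfer of the sp3 CH2OH group from tin is slow, so butyl transfer, protodebromination, Diels–Alder dimerization or dehydrative aromatization of the diene may overtake the coupling. The fallback brings the carbon in as carbon monoxide instead of as an organotin nucleophile. Setting out from 2, Heck-type methoxycarbonylation (CO 1 atm, MeOH, Et3N, PdCl2(PPh3)2, DMF, 60 °C) should give methyl (5S,6R)-5-[(tert-butyldimethylsilyl)oxy]-6-hydroxycyclohexa-1,3-diene-1-carboxylate F1. 1,2-Reduction of the ester with i-Bu2AlH (CH2Cl2, −78 °C) should then give the carbinol, rejoining the route at 4.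

Step 5. What may go wrong: attack of phosphorus on the peroxide oxygen at the quaternary C1, or ionization of the tertiary C1–O bond from a cyclic phosphorane, would lead to the regioisomeric C4–C5 oxirane; thermal or base-induced drift of the peroxide (bis-epoxide, hydroxy-enone) may also intervene. The fallback separates O–O cleavage from C–O activation, so that the class of alcohol decides the regiochemistry rather than the point of phosphorus attack. Setting out from 7, thiourea (MeOH, rt) should reduce the peroxide to the cis-ene-1,4-diol F2, with the tertiary C1 hydroxyl and the secondary allylic C4 hydroxyl on the same face. Mitsunobu-type cyclodehydration (PPh3, diisopropyl azodicarboxylate, THF, 0 °C) can activate only the secondary C4 hydroxyl. Because a direct 1,4-closure is impossible for cis-disposed groups, the tertiary oxygen should close syn-SN2′ onto C6, rejoining the route at 9.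

Step 7. What may go wrong: the free carboxylic acid may open the acid-sensitive vinyl oxirane before the oxyphosphonium at the flanked C3 is displaced, or the displacement may leak to SN2′ capture at C5 or to elimination. The fallback uses a preformed sulfonate and a carboxylate salt, with no free acid and no redox condensation. Setting out from 10, MsCl/Et3N (CH2Cl2, −20 °C) should give the C3 mesylate F3. SN2 displacement with CsO2CCH2Cl (18-crown-6, toluene, rt to 40 °C) should then deliver the inverted ester, rejoining the route at 11.

**Further compounds**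

F1 | step 2 | methyl (5S,6R)-5-[(tert-butyldimethylsilyl)oxy]-6-hydroxycyclohexa-1,3-diene-1-carboxylate | COC(=O)C1=CC=C[C@H](O[Si](C)(C)C(C)(C)C)[C@@H]1O
F2 | step 5 | cis-ene-1,4-diol from O–O reduction of 7: [6-(benzoyloxy)-5-[(tert-butyldimethylsilyl)oxy]-1,4-dihydroxycyclohex-2-en-1-yl]methyl benzoate, both hydroxyls on the face anti to the C5/C6 oxygens | O=C(OC[C@]1(O)C=C[C@@H](O)[C@H](O[Si](C)(C)C(C)(C)C)[C@@H]1OC(=O)c1ccccc1)c1ccccc1
F3 | step 7 | C3 methanesulfonate of 10: [(1S,2S,3S,6S)-2-(benzoyloxy)-3-(methanesulfonyloxy)-7-oxabicyclo[4.1.0]hept-4-en-1-yl]methyl benzoate | O=C(OC[C@]12O[C@H]1C=C[C@H](OS(C)(=O)=O)[C@@H]2OC(=O)c1ccccc1)c1ccccc1
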